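**Plan**

- Retrosynthesis cuts, in this order: the twelve phenolic O–allyl bonds and one O–Si bond; the C4–O bond of the interflavan ether on the side of the middle unit (the oxygen stays on the lower unit); in the middle unit the two bonds O1–C2 and C4a–C4 of pyran ring C, which removes the whole C2–C3–C4 bridge; the C4–C8 bond between the upper unit and the remaining phloroglucinol ring.
- Forward: the upper flavan (from (−)-epicatechin) is joined through C4 to 3,5-bis(allyloxy)phenol; ring C of the middle unit is then annulated onto that phenol with a cis-epoxy aldehyde; the lower flavan (from (+)-epicatechin, oxygenated and inverted at C4) is attached last through oxygen; deprotection ends the route.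
- Enabling feature: ring A of the middle unit is a phloroglucinol ring, so O1 and C4a are the oxygen and ortho carbon of one free phenol (a 1,3-dinucleophile), while C2 and C4 of ring C are a benzylic C–O carbon and a carbinol carbon in 1,3-relation, the two electrophilic carbons of a 3-aryloxirane-2-carbaldehyde.
- Stereochemistry: C2/C3 of the upper and lower units come from the chiral pool; C2/C3 of the middle unit come from one catalytic asymmetric cis-epoxidation (C2 relayed by inversion); the three C4 centres are set by substrate control (cation capture trans to the 3-oxygen twice, the second time stereoconvergently; hydride delivery anti to the 3-oxygen once).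

Key step: step 9

Remark: the SMILES is read as two (2R,3R) 2,3-cis units, each substituted at C4 trans to its 3-OH (upper C4–C8 bond, middle C4–O bond), and a lower (2S,3S) 2,3-cis unit whose C4–O is cis to its 3-OH; α/β refer to the usual flavan drawing, in which the 2-aryl group of a (2R) unit is α.
Remark: (+)-epicatechin, the (2S,3S) enantiomer, is taken to be purchasable.

Step 1
Reactants: 1 3,4-dihydroxybenzaldehyde
Product: 2 3,4-bis(allyloxy)benzaldehyde
Conditions: allyl bromide (2.5 equiv), K2CO3, DMF, 60 °C
Reagents that add atoms: allyl bromide, C=CCBr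
Why: Williamson etherification of both phenols should be clean because the phenoxides are unhindered O-nucleophiles and the aldehyde is inert to K2CO3.

Step 2
Reactants: 2 3,4-bis(allyloxy)benzaldehyde; 3 methyl bis(2,2,2-trifluoroethyl)phosphonoacetate
Product: 4 methyl (Z)-3-[3,4-bis(allyloxy)phenyl]acrylate
Conditions: KN(SiMe3)2, 18-crown-6, THF, −78 °C
Reagents that add atoms: none
Why: Still–Gennari olefination, in which the electron-poor phosphonate makes elimination from the kinetically formed adduct fast and should give the Z-enoate.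

Step 3
Reactants: 4 methyl (Z)-3-[3,4-bis(allyloxy)phenyl]acrylate
Product: 5 methyl (2S,3S)-3-[3,4-bis(allyloxy)phenyl]oxirane-2-carboxylate (cis-glycidate)
Conditions: (S,S)-N,N′-bis(3,5-di-tert-butylsalicylidene)-1,2-cyclohexanediaminomanganese chloride, (S,S)-(salen)MnCl (6 mol %), 4-phenylpyridine N-oxide (0.25 equiv), aq. NaOCl (pH 11.3), CH2Cl2, 4 °C
Reagents that add atoms: sodium hypochlorite, [Na+].[O-]Cl
Why: Jacobsen–Katsuki epoxidation of a Z-cinnamate, in which the chiral oxo-manganese salen complex selects one face of the conjugated cis-alkene and so sets both oxirane carbons as (2S,3S); the isolated terminal allyl alkenes react far more slowly, and the minor trans-epoxide should be removable by chromatography.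

Step 4
Reactants: 5 methyl (2S,3S)-3-[3,4-bis(allyloxy)phenyl]oxirane-2-carboxylate
Product: 6 (2S,3S)-3-[3,4-bis(allyloxy)phenyl]oxirane-2-carbaldehyde (cis-epoxy aldehyde)
Conditions: iBu2AlH (1.05 equiv), CH2Cl2, −78 °C; MeOH, then aq. sodium potassium tartrate; used at once
Reagents that add atoms: none
Why: partial ester reduction should stop at the aluminium hemiacetal, which is held at −78 °C by chelation to the oxirane oxygen and releases the aldehyde only on work-up; the α-carbon is an oxirane carbon and should not epimerise.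

Step 5
Reactants: 7 (−)-epicatechin
Product: 8 5,7,3′,4′-tetra-O-allyl-(−)-epicatechin
Conditions: allyl bromide (4.4 equiv), K2CO3, DMF, 0 °C → rt, argon
Reagents that add atoms: allyl bromide, C=CCBr
Why: Williamson etherification of the four phenols only, since K2CO3 does not deprotonate the secondary 3-OH (the selectivity of the standard tetra-O-benzylation); no stereocentre is touched.

Step 6
Reactants: 8 5,7,3′,4′-tetra-O-allyl-(−)-epicatechin
Product: 9 (2R,3R,4S)-5,7,3′,4′-tetra-O-allyl-4β-(2-ethoxyethoxy)epicatechin
Conditions: DDQ (2 equiv), 2-ethoxyethanol (5 equiv), CH2Cl2, rt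
Reagents that add atoms: 2-ethoxyethanol, CCOCCO
Why: benzylic oxidation by hydride abstraction at C4 gives the flavan-4-yl cation stabilised by the three oxygens of ring A, and the alcohol should add anti to the axial 3-OH (4β, 3,4-trans) as in the tetra-O-benzyl series; aryl allyl ethers are inert to DDQ at rt.

Step 7
Reactants: 10 phloroglucinol
Product: 11 3,5-bis(allyloxy)phenol
Conditions: allyl bromide (2.0 equiv), K2CO3, DMF, rt; chromatography
Reagents that add atoms: allyl bromide, C=CCBr
Why: partial Williamson etherification, the usual entry to 3,5-dialkoxyphenols; it is statistical, and the di-ether should be separable from mono- and tri-ether.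

Step 8
Reactants: 9 (2R,3R,4S)-tetra-O-allyl-4β-(2-ethoxyethoxy)epicatechin; 11 3,5-bis(allyloxy)phenol (3 equiv)
Product: 12 2-[(2R,3R,4S)-5,7,3′,4′-tetra-O-allyl-epicatechin-4β-yl]-3,5-bis(allyloxy)phenol
Conditions: Me3SiOTf (0.2 equiv), CH2Cl2, −78 °C
Reagents that add atoms: none
Why: Friedel–Crafts alkylation by the flavan-4-yl cation released from the 4-alkoxy group, as in procyanidin syntheses; the arene should attack through the carbon between OH and O-allyl (less hindered than the carbon between two allyloxy groups) and anti to the 3-OH, which sets the 4β (3,4-trans) C–C bond.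

Step 9
Reactants: 12 2-[(2R,3R,4S)-tetra-O-allyl-epicatechin-4β-yl]-3,5-bis(allyloxy)phenol; 6 (2S,3S)-3-[3,4-bis(allyloxy)phenyl]oxirane-2-carbaldehyde (1.3 equiv)
Product: 14 octa-O-allyl epicatechin-(4β→8)-epicatechin-4-ol (mixture of C4 epimers of the new unit), via epoxy alcohol 13 (not isolated)
Conditions: Ti(OiPr)4 (2.2 equiv), 4 Å MS, CH2Cl2, −30 °C → rt; aq. sodium potassium tartrate work-up
Reagents that add atoms: none
Why: Proposed new method: Ligand exchange turns the single free phenol of 12 into an aryloxytitanium species that binds the aldehyde of 6, so the one free ring carbon ortho to that oxygen adds to the carbonyl through a six-membered metal-bound transition state (C4a–C4 bond) and gives the titanium alkoxide of epoxy alcohol 13; the titanium, now chelated by the C4 alkoxide and the oxirane oxygen, activates the epoxide and the aryl oxygen opens it at the benzylic carbon (O1–C2 bond). The closest known reaction types are the ortho-specific hydroxyalkylation of magnesium or titanium phenoxides with chiral α-oxygenated aldehydes, the Ti(OiPr)4-mediated C3-selective opening of 2,3-epoxy alcohols, and the cyclisation of 2′-hydroxychalcone epoxides to dihydroflavonols; their fusion into one annulation with an α,β-epoxy aldehyde is the untested part. Ring C closes in the 6-endo-tet mode at the aryl-substituted oxirane carbon, favoured over the 5-exo mode at C3 by benzylic activation and by the C3-selectivity of titanium-chelated epoxy alcohols. C2 is set by inversion at that oxirane carbon, so the (2S,3S) cis-epoxide made by catalysis in step 3 is relayed into the 2,3-cis (2R,3R) arrangement, C3 is carried over untouched, and C4 forms under the influence of the adjacent oxirane (Felkin–Anh or chelate control) but need not be uniform because step 10 ionises it. The step needs attack at the carbon ortho, not para, to the free OH, 6-endo opening, and clean SN2 character: the first is secured by the lone free phenol as metal-directing group with every other ring fully etherified, the second by the benzylic position, and the third by a halide-free, only moderately Lewis acidic titanium alkoxide at low temperature, which avoids halohydrin double inversion and a free benzylic cation.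

Step 10
Reactants: 14 octa-O-allyl epicatechin-(4β→8)-epicatechin-4-ol (C4 epimers)
Product: 15 octa-O-allyl epicatechin-(4β→8)-4β-(benzylsulfanyl)epicatechin
Conditions: BnSH (5 equiv), BF3·OEt2 (0.2 equiv), CH2Cl2, −40 °C
Reagents that add atoms: phenylmethanethiol, SCc1ccccc1
Why: Lewis-acid ionisation of the benzylic 4-OH of either epimer gives the same flavan-4-yl cation, which the thiol should capture anti to the axial 3-OH, so the mixture converges on the 4β-thioether (the reaction type of flavan thiolysis); at −40 °C the interflavan C–C bond should not be cleaved.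

Step 11
Reactants: 16 (+)-epicatechin
Product: 17 5,7,3′,4′-tetra-O-allyl-(+)-epicatechin
Conditions: allyl bromide (4.4 equiv), K2CO3, DMF, 0 °C → rt, argon
Reagents that add atoms: allyl bromide, C=CCBr
Why: the same phenol-selective Williamson etherification as in step 5, applied to the enantiomer.

Step 12
Reactants: 17 5,7,3′,4′-tetra-O-allyl-(+)-epicatechin
Product: 18 (2S,3S)-5,7,3′,4′-tetra-O-allyl-3-O-(tert-butyldimethylsilyl)epicatechin
Conditions: TBSCl, imidazole, DMF, 40 °C
Reagents that add atoms: tert-butyldimethylsilyl chloride, CC(C)(C)[Si](C)(C)Cl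
Why: silylation of the only free hydroxyl; the axial 3-OH is hindered, hence the concentrated, warm conditions.

Step 13
Reactants: 18 (2S,3S)-tetra-O-allyl-3-O-TBS-epicatechin
Product: 19 (2S,3S,4R)-tetra-O-allyl-3-O-TBS-epicatechin-4-ol (4-OH trans to 3-OTBS)
Conditions: DDQ (1.5 equiv), CH2Cl2/H2O (18:1), rt
Reagents that add atoms: water, O
Why: the C4 oxidation of step 6 with water as nucleophile, which should add anti to the 3-OTBS; any cis-epimer is harmless because step 14 oxidises both epimers to the same ketone.

Step 14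
Reactants: 19 (2S,3S,4R)-tetra-O-allyl-3-O-TBS-epicatechin-4-ol
Product: 20 (2S,3R)-5,7-bis(allyloxy)-2-[3,4-bis(allyloxy)phenyl]-3-(tert-butyldimethylsilyloxy)chroman-4-one (2,3-cis)
Conditions: Dess–Martin periodinane, CH2Cl2, 0 °C → rt
Reagents that add atoms: none
Why: Dess–Martin oxidation of the benzylic alcohol under non-basic conditions, so that the 2,3-cis ketone (C3–H α to the carbonyl) should not epimerise.

Step 15
Reactants: 20 (2S,3R)-3-silyloxychroman-4-one
Product: 21 (2S,3S,4S)-tetra-O-allyl-3-O-TBS-epicatechin-4-ol (all-cis: 2-aryl, 3-O and 4-OH on one face)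
Conditions: NaBH4, THF/MeOH, −20 °C
Reagents that add atoms: none
Why: hydride should add to the carbonyl face anti to the axial 3-OTBS (Felkin–Anh, the 2-aryl group being equatorial), which places the new 4-OH cis to the 3-oxygen.

Step 16
Reactants: 15 octa-O-allyl epicatechin-(4β→8)-4β-(benzylsulfanyl)epicatechin; 21 (2S,3S,4S)-tetra-O-allyl-3-O-TBS-epicatechin-4-ol (2 equiv)
Product: 22 dodeca-O-allyl 3-O-TBS trimer, epicatechin-(4β→8)-epicatechin-(4β→O→4)-[all-cis (2S,3S,4S) unit]
Conditions: AgBF4 (2.5 equiv), 2,6-di-tert-butyl-4-methylpyridine (3 equiv), 4 Å MS, THF, −40 → 0 °C, dark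
Reagents that add atoms: none
Why: thiophilic activation, in which the silver ion binds sulfur and releases the middle-unit C4 cation under non-acidic conditions where neither the benzylic 4-OH of 21 nor the product ether ionises (so the all-cis C4–O centre of the lower unit is retained); the alcohol, kinetically a better nucleophile than the alkoxy-arenes, should add anti to the axial 3-OH to give the 4β-ether, and the hindered base removes the proton so that O-alkylation is not reversed in favour of C-arylation.

Step 17
Reactants: 22 dodeca-O-allyl 3-O-TBS trimer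
Product: 23 dodeca-O-allyl trimer (all secondary hydroxyls free)
Conditions: Bu4NF (3 equiv), THF, rt
Reagents that add atoms: none
Why: fluoride cleaves the Si–O bond of the secondary silyl ether; the aryl allyl ethers and the benzylic ether are inert to fluoride.

Step 18
Reactants: 23 dodeca-O-allyl trimer
Product: 24 target compound
Conditions: Pd(PPh3)4 (30 mol %, 2.5 mol % per allyl group), morpholine (40 equiv), degassed THF, rt, argon; Sephadex LH-20
Reagents that add atoms: none
Why: Tsuji–Trost deallylation, in which zerovalent palladium ionises each aryl allyl ether to a π-allyl complex and a phenoxide and morpholine traps the allyl group; the near-neutral, non-reducing conditions should leave the acid- and hydrogenolysis-labile benzylic C4–O–C4 ether and the interflavan C–C bond intact.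

**Compound list**

1 | 3,4-dihydroxybenzaldehyde | O=Cc1ccc(O)c(O)c1 | starting material
2 | 3,4-bis(allyloxy)benzaldehyde | O=Cc1ccc(OCC=C)c(OCC=C)c1 | intermediate
3 | methyl bis(2,2,2-trifluoroethyl)phosphonoacetate | COC(=O)CP(=O)(OCC(F)(F)F)OCC(F)(F)F | starting material
4 | methyl (Z)-3-[3,4-bis(allyloxy)phenyl]acrylate | COC(=O)/C=C\c1ccc(OCC=C)c(OCC=C)c1 | intermediate
5 | methyl (2S,3S)-3-[3,4-bis(allyloxy)phenyl]oxirane-2-carboxylate (cis) | COC(=O)[C@H]1O[C@H]1c1ccc(OCC=C)c(OCC=C)c1 | intermediate
6 | (2S,3S)-3-[3,4-bis(allyloxy)phenyl]oxirane-2-carbaldehyde (cis) | O=C[C@H]1O[C@H]1c1ccc(OCC=C)c(OCC=C)c1 | intermediate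
7 | (−)-epicatechin, (2R,3R) | Oc1cc(O)c2c(c1)O[C@H](c1ccc(O)c(O)c1)[C@H](O)C2 | starting material
8 | 5,7,3′,4′-tetra-O-allyl-(−)-epicatechin | C=CCOc1cc(OCC=C)c2c(c1)O[C@H](c1ccc(OCC=C)c(OCC=C)c1)[C@H](O)C2 | intermediate
9 | (2R,3R,4S)-5,7,3′,4′-tetra-O-allyl-4β-(2-ethoxyethoxy)epicatechin (4-O trans to 3-OH) | C=CCOc1cc(OCC=C)c2c(c1)O[C@H](c1ccc(OCC=C)c(OCC=C)c1)[C@H](O)[C@H]2OCCOCC | intermediate
10 | phloroglucinol | Oc1cc(O)cc(O)c1 | starting material
11 | 3,5-bis(allyloxy)phenol | Oc1cc(OCC=C)cc(OCC=C)c1 | intermediate
12 | 2-[(2R,3R,4S)-5,7,3′,4′-tetra-O-allyl-epicatechin-4β-yl]-3,5-bis(allyloxy)phenol | C=CCOc1cc(OCC=C)c2c(c1)O[C@H](c1ccc(OCC=C)c(OCC=C)c1)[C@H](O)[C@H]2c1c(O)cc(OCC=C)cc1OCC=C | intermediate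
13 | epoxy alcohol: 12 bearing, at the free carbon ortho to OH, a CH(OH) group bonded to C2 of the (2R,3S)-3-aryloxirane (carbinol configuration open); formed as its titanium alkoxide | C=CCOc1cc(OCC=C)c2c(c1)O[C@H](c1ccc(OCC=C)c(OCC=C)c1)[C@H](O)[C@H]2c1c(O)c(C(O)[C@H]3O[C@H]3c3ccc(OCC=C)c(OCC=C)c3)c(OCC=C)cc1OCC=C | intermediate (not isolated)
14 | octa-O-allyl epicatechin-(4β→8)-epicatechin-4-ol; new unit (2R,3R), 2,3-cis, C4 epimer mixture | C=CCOc1cc(OCC=C)c2c(c1)O[C@H](c1ccc(OCC=C)c(OCC=C)c1)[C@H](O)[C@H]2c1c(OCC=C)cc(OCC=C)c2c1O[C@H](c1ccc(OCC=C)c(OCC=C)c1)[C@H](O)C2O | intermediate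
15 | octa-O-allyl epicatechin-(4β→8)-4β-(benzylsulfanyl)epicatechin (S trans to 3-OH) | C=CCOc1cc(OCC=C)c2c(c1)O[C@H](c1ccc(OCC=C)c(OCC=C)c1)[C@H](O)[C@H]2c1c(OCC=C)cc(OCC=C)c2c1O[C@H](c1ccc(OCC=C)c(OCC=C)c1)[C@H](O)[C@H]2SCc1ccccc1 | intermediate
16 | (+)-epicatechin, (2S,3S) | Oc1cc(O)c2c(c1)O[C@@H](c1ccc(O)c(O)c1)[C@@H](O)C2 | starting material
17 | 5,7,3′,4′-tetra-O-allyl-(+)-epicatechin | C=CCOc1cc(OCC=C)c2c(c1)O[C@@H](c1ccc(OCC=C)c(OCC=C)c1)[C@@H](O)C2 | intermediate
18 | (2S,3S)-5,7,3′,4′-tetra-O-allyl-3-O-(tert-butyldimethylsilyl)epicatechin | C=CCOc1cc(OCC=C)c2c(c1)O[C@@H](c1ccc(OCC=C)c(OCC=C)c1)[C@@H](O[Si](C)(C)C(C)(C)C)C2 | intermediate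
19 | (2S,3S,4R)-tetra-O-allyl-3-O-TBS-epicatechin-4-ol (4-OH trans to 3-OTBS) | C=CCOc1cc(OCC=C)c2c(c1)O[C@@H](c1ccc(OCC=C)c(OCC=C)c1)[C@@H](O[Si](C)(C)C(C)(C)C)[C@@H]2O | intermediate
20 | (2S,3R)-5,7-bis(allyloxy)-2-[3,4-bis(allyloxy)phenyl]-3-(tert-butyldimethylsilyloxy)chroman-4-one (2,3-cis) | C=CCOc1cc(OCC=C)c2c(c1)O[C@@H](c1ccc(OCC=C)c(OCC=C)c1)[C@@H](O[Si](C)(C)C(C)(C)C)C2=O | intermediate
21 | (2S,3S,4S)-tetra-O-allyl-3-O-TBS-epicatechin-4-ol (all-cis) | C=CCOc1cc(OCC=C)c2c(c1)O[C@@H](c1ccc(OCC=C)c(OCC=C)c1)[C@@H](O[Si](C)(C)C(C)(C)C)[C@H]2O | intermediate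
22 | dodeca-O-allyl 3-O-TBS trimer: epicatechin-(4β→8)-epicatechin-(4β→O→4)-all-cis (2S,3S,4S) unit, silyl ether on the 3-O of the lower unit | C=CCOc1cc(OCC=C)c2c(c1)O[C@H](c1ccc(OCC=C)c(OCC=C)c1)[C@H](O)[C@H]2c1c(OCC=C)cc(OCC=C)c2c1O[C@H](c1ccc(OCC=C)c(OCC=C)c1)[C@H](O)[C@H]2O[C@H]1c2c(OCC=C)cc(OCC=C)cc2O[C@@H](c2ccc(OCC=C)c(OCC=C)c2)[C@H]1O[Si](C)(C)C(C)(C)C | intermediate
23 | dodeca-O-allyl trimer (three free secondary OH) | C=CCOc1cc(OCC=C)c2c(c1)O[C@H](c1ccc(OCC=C)c(OCC=C)c1)[C@H](O)[C@H]2c1c(OCC=C)cc(OCC=C)c2c1O[C@H](c1ccc(OCC=C)c(OCC=C)c1)[C@H](O)[C@H]2O[C@H]1c2c(OCC=C)cc(OCC=C)cc2O[C@@H](c2ccc(OCC=C)c(OCC=C)c2)[C@H]1O | intermediate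
24 | CNP0310719.1 | Oc1cc(O)c2c(c1)O[C@H](c1ccc(O)c(O)c1)[C@H](O)[C@H]2c1c(O)cc(O)c2c1O[C@H](c1ccc(O)c(O)c1)[C@H](O)[C@H]2O[C@H]1c2c(O)cc(O)cc2O[C@@H](c2ccc(O)c(O)c2)[C@H]1O | target

**Step count and risks**

Total step count: 18. Longest linear sequence: 9 steps (1, 2, 3, 4, 9, 10, 16, 17, 18).

Most likely to fail, first: step 9. The benzylic oxirane carbon carries an electron-rich aryl group and may open with SN1 character, which would erode the inversion and let the 2,3-trans ring form. The epoxy aldehyde may also rearrange on titanium before the C–C bond forms, or the titanium salicyl alkoxide may revert or collapse to a quinone methide. The fallback gives up the annulation and buys ring C of the middle unit with a second molecule of epicatechin, using only known flavan chemistry. It sets out from 9 and 8: Me3SiOTf-mediated Friedel–Crafts coupling of 9 with excess 8 (4 equiv, CH2Cl2, −78 °C) should give octa-O-allyl epicatechin-(4β→8)-epicatechin F1. Oxidation of its only C4 methylene with DDQ and 2-ethoxyethanol should give the 4β-(2-ethoxyethoxy) dimer F2. Exchange with BnSH and BF3·OEt2 at −40 °C comes back to the route at 15.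

Second: step 16. Two hindered secondary centres have to be joined through oxygen; capture of the cation by the alcohol may be too slow, so that irreversible C-arylation by the alkoxy-substituted rings A (self-condensation or attack by the lower unit) or attack from the wrong face takes over. The fallback changes the nucleophile into a pre-formed metal alkoxide, so that O-capture releases no proton and cannot be reversed. It sets out from 21, which with (Bu3Sn)2O in refluxing toluene (water removed) should give the tributylstannyl ether F3. F3 is combined with 15 and AgOTf (4 Å MS, toluene/THF, −40 °C, KF work-up), as in stannyl-ether glycosylations, and comes back to the route at 22.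

Third: step 8. The cation may attack the phenol 11 partly at the carbon between the two allyloxy groups or at oxygen, and the product may be alkylated a second time, so that the phenol needed for the annulation is obtained as a mixture. The fallback removes the regiochemical question by using a symmetrical nucleophile. It sets out from 9 and 10: BF3·OEt2 in THF–CH2Cl2 at 0 °C with excess phloroglucinol should give 2-[(2R,3R,4S)-tetra-O-allyl-epicatechin-4β-yl]benzene-1,3,5-triol F4, in which all ring carbons of the nucleophile were equivalent. Twofold allylation (allyl bromide 2.0 equiv, K2CO3, DMF) should take the unhindered para-hydroxyl first and then either of the two equivalent hindered ones, and comes back to the route at 12.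

Further compounds
F1 | step 9 | octa-O-allyl epicatechin-(4β→8)-epicatechin | C=CCOc1cc(OCC=C)c2c(c1)O[C@H](c1ccc(OCC=C)c(OCC=C)c1)[C@H](O)[C@H]2c1c(OCC=C)cc(OCC=C)c2c1O[C@H](c1ccc(OCC=C)c(OCC=C)c1)[C@H](O)C2
F2 | step 9 | octa-O-allyl epicatechin-(4β→8)-4β-(2-ethoxyethoxy)epicatechin | C=CCOc1cc(OCC=C)c2c(c1)O[C@H](c1ccc(OCC=C)c(OCC=C)c1)[C@H](O)[C@H]2c1c(OCC=C)cc(OCC=C)c2c1O[C@H](c1ccc(OCC=C)c(OCC=C)c1)[C@H](O)[C@H]2OCCOCC
F3 | step 16 | (2S,3R,4S)-tetra-O-allyl-3-O-TBS-4-O-(tributylstannyl)epicatechin-4-ol | C=CCOc1cc(OCC=C)c2c(c1)O[C@@H](c1ccc(OCC=C)c(OCC=C)c1)[C@@H](O[Si](C)(C)C(C)(C)C)[C@H]2O[Sn](CCCC)(CCCC)CCCC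
F4 | step 8 | 2-[(2R,3R,4S)-5,7,3′,4′-tetra-O-allyl-epicatechin-4β-yl]benzene-1,3,5-triol | C=CCOc1cc(OCC=C)c2c(c1)O[C@H](c1ccc(OCC=C)c(OCC=C)c1)[C@H](O)[C@H]2c1c(O)cc(O)cc1O
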